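4 amounts are asked of this flask, and the ledger to keep for them is that of Q.

| flask | E | Q | remark | time |
|---|---|---|---|---|
| ochre | 0.073 M | 0.65 equiv | run made earlier |  |
| violet | 0.073 M | 0.98 equiv | run made earlier |  |
| green | 0.15 M | 1.3 equiv | run made earlier |  |
| flask | 0.073 M | 1.30 equiv |  | 6.0 h |

| run | time / h | E / % | L / % |
|---|---|---|---|
| ochre | 0.333 | 78.0 | 13.5 |
| ochre | 1.00 | 57.7 | 20.8 |
| ochre | 1.50 | 52.7 | 21.5 |
| ochre | 2.50 | 44.6 | 18.9 |
| ochre | 4.00 | 41.9 | 12.6 |
| ochre | 5.00 | 40.2 | 11.4 |
| ochre | 6.00 | 39.5 | 7.9 |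
| violet | 0.833 | 49.3 | 27.7 |
| violet | 1.50 | 36.3 | 24.7 |
| violet | 2.50 | 29.0 | 20.1 |
| violet | 3.00 | 24.1 | 19.4 |
| violet | 4.00 | 22.1 | 15.5 |
| violet | 5.00 | 20.8 | 11.2 |
| violet | 6.00 | 20.6 | 11.1 |
| green | 0.500 | 31.6 | 30.6 |
| green | 1.50 | 14.6 | 22.9 |
| green | 3.00 | 8.3 | 12.5 |
| green | 4.00 | 7.8 | 10.3 |
| green | 6.00 | 7.2 | 6.8 |

(standard deviation of a reading: 1 percentage point)

* amount of E at 6.0 h, in percent of the E charged
* amount of L at 6.0 h, in percent of the E charged
* amount of X at 6.0 h, in percent of the E charged
* amount of G at 6.0 h, in percent of the E charged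

- what was read earlier has a scatter of 1 percentage point, one standard deviation

Double addition to every E takes 2 equivalents and the flask has 1.30 equiv, so Q is the limiting reagent. Enter it in percent of the E charged. The first entry is one Q for each E that adds it, giving a mono adduct, L or X. The second entry is one more Q for each G, and the third is unspent Q. You need E, and the green run supplies it: with the same equivalents, its concentration times time at 3.00 h is 1.03 times the flask's at 6.0 h, so I freeze that product and take its reading, E 8.3 %. The Q surplus, Q charged less E reacted, which counts every reacted E as having taken one Q, is then 38.3 % for the flask, and it should pay for G and unspent Q together.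

Try the same entry on the ochre run. At 6.00 h its surplus stands at 4.50 %, yet L has fallen 14 percentage points from its highest reading, more than that surplus. That gap of about 9.1 points, a reading with its scatter, is a rough lower estimate of the L that left by a step costing no Q, not its amount. In the flask, the E that reacted and does not stand as G is shared among L, X and whatever steps costing no Q make, and the surplus does not say how, so I commit to E and the surplus and leave the split open.

The forecast gives E 10 %, L 8 %, X 57 % and G 25 %, holding that “The Q budget caps G near 35”.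

The flask gives E 7.60 %, L 8.64 %, X 24.6 % and G 31.3 %.

    L → Z (k = 0.220 h⁻¹)
    E + Q → X + J (k = 5.40 L mol⁻¹ h⁻¹)
    E + L → D (k = 1.30 L mol⁻¹ h⁻¹)
    Q + X → G + J (k = 0.230 L mol⁻¹ h⁻¹)
    E + Q → L + J (k = 14.0 L mol⁻¹ h⁻¹)
    Q + L → G + J (k = 12.0 L mol⁻¹ h⁻¹)

Beside these the flask holds Z 23.3 %, reached from L without Q. Against the surplus of 38.3 % stand G and unspent Q, the latter 8.65 % of the E charged, together 39.9 %. In the neighbouring flask with 0.330 equiv of Q, the same entry gives a surplus of −1.56 %, and that flask holds D 7.32 %, which counts two E per D, one of them taken up without Q. Adding that E, 3.66 %, brings the surplus of that flask to 2.10 %, against G with unspent Q at 2.10 %.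

(Readings and results stem from a simulated flask for an exercise, noise included.)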